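**Retrosynthetic overview**

1. Target ⇒ two molecules of (S)-herbertenediol; the aryl–CH2–aryl bond is made last by an oxidative quinone-methide dehydrodimerisation of the free catechol.
2. (S)-Herbertenediol ⇒ its dimethyl ether ⇒ (R)-2-aryl-2-methylcyclopentanone; C=O becomes CMe2 by methylenation, cyclopropanation and hydrogenolysis, which avoids a carbocation next to the benzylic quaternary centre.
3. Cyclopentanone ⇒ spiro-epoxide of an aryl(methyl)alkylidenecyclobutane by stereospecific ring expansion; the stereocentre comes from an organocatalytic (chiral dioxirane) epoxidation of the achiral tetrasubstituted alkene.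
4. Alkene ⇒ aryl methyl ketone + cyclobutyl Wittig salt; ketone ⇒ ortho-lithiation of 3,4-dimethoxytoluene.
5. Ring order: arene and cyclobutane are bought; oxirane (step 3) → cyclopentane by ring expansion (step 4) → transient cyclopropane (step 6, opened in step 7); the two monomers are joined in step 9.

Assumption: 1, 2 and 5 are catalogue compounds, and the facial sense of the epoxidation is assigned by analogy; if the catalyst antipode at hand gives (R)-8, the retentive LiI-mediated ring expansion replaces the invertive Et2AlCl one so that (R)-9 results either way.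

**Step 1**
Reactants: 1 3,4-dimethoxytoluene; 2 N-methoxy-N-methylacetamide
Product: 4 1-(2,3-dimethoxy-5-methylphenyl)ethan-1-one, via aryllithium 3 (not isolated)
Conditions: n-BuLi, TMEDA, THF, 0 °C → rt; then 2, −78 → 0 °C; aq HCl
Reagents that add atoms: none
Why: Directed ortho-metalation puts lithium at the OMe-flanked C–H that is not next to the methyl group, and the Weinreb ketone synthesis stops cleanly at the methyl ketone.

**Step 2**
Reactants: 4 1-(2,3-dimethoxy-5-methylphenyl)ethan-1-one; 5 cyclobutyltriphenylphosphonium bromide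
Product: 7 1-(1-cyclobutylideneethyl)-2,3-dimethoxy-5-methylbenzene, via phosphorus ylide 6 (not isolated)
Conditions: 5, KOtBu, PhMe, rt; then 4, 100 °C
Reagents that add atoms: none
Why: Wittig olefination with the non-stabilised cyclobutylidene ylide gives the achiral tetrasubstituted alkene, with no E/Z issue because the cyclobutylidene end is symmetric.

**Step 3**
Reactants: 7 1-(1-cyclobutylideneethyl)-2,3-dimethoxy-5-methylbenzene
Product: 8 (2S)-2-(2,3-dimethoxy-5-methylphenyl)-2-methyl-1-oxaspiro[2.3]hexane
Conditions: Shi N-aryl oxazolidinone ketone catalyst (30 mol %), Oxone, K2CO3, Bu4NHSO4, DME/DMM–aq buffer, −10 → 0 °C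
Reagents that add atoms: Oxone (potassium peroxymonosulfate), [K+].[O-]S(=O)(=O)OO
Why: Shi asymmetric epoxidation: the chiral dioxirane formed from the ketone organocatalyst and Oxone delivers oxygen to one enantiotopic face of the achiral alkene through a spiro transition state, setting the first stereocentre as (S) under catalyst control.

**Step 4**
Reactants: 8 (2S)-2-(2,3-dimethoxy-5-methylphenyl)-2-methyl-1-oxaspiro[2.3]hexane (used crude)
Product: 9 (2R)-2-(2,3-dimethoxy-5-methylphenyl)-2-methylcyclopentan-1-one
Conditions: Et2AlCl (1.0 equiv), PhMe, −78 °C; aq Rochelle salt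
Reagents that add atoms: none
Why: Lewis-acid-promoted Meinwald-type (semipinacol) ring expansion: a cyclobutane C–C bond migrates anti to the breaking benzylic C–O bond, so strain release drives cyclobutane → cyclopentanone and the stereocentre is transferred with inversion to give (R)-9.

**Step 5**
Reactants: 9 (2R)-2-(2,3-dimethoxy-5-methylphenyl)-2-methylcyclopentan-1-one
Product: 10 1,2-dimethoxy-5-methyl-3-[(1S)-1-methyl-2-methylidenecyclopentyl]benzene
Conditions: Ph3PCH3Br, KOtBu, PhMe, 90 °C
Reagents that add atoms: methyltriphenylphosphonium bromide, C[P+](c1ccccc1)(c1ccccc1)c1ccccc1.[Br-]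
Why: Wittig methylenation under forcing conditions for a hindered ketone; the quaternary stereocentre has no α-hydrogen and cannot epimerise (the descriptor changes to S only through CIP priorities).

**Step 6**
Reactants: 10 1,2-dimethoxy-5-methyl-3-[(1S)-1-methyl-2-methylidenecyclopentyl]benzene
Product: 11 (4S)-4-(2,3-dimethoxy-5-methylphenyl)-4-methylspiro[2.4]heptane
Conditions: Et2Zn, CH2I2, CH2Cl2, 0 °C → rt
Reagents that add atoms: diiodomethane, ICI
Why: Simmons–Smith (Furukawa) cyclopropanation transfers CH2 to the 1,1-disubstituted alkene in a concerted way, so no cation forms beside the aryl-bearing quaternary carbon.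

**Step 7**
Reactants: 11 (4S)-4-(2,3-dimethoxy-5-methylphenyl)-4-methylspiro[2.4]heptane
Product: 12 1,2-dimethoxy-5-methyl-3-[(1S)-1,2,2-trimethylcyclopentyl]benzene
Conditions: H2 (1–3 atm), PtO2 (cat.), AcOH, rt
Reagents that add atoms: none
Why: Catalytic hydrogenolysis cleaves the least hindered CH2–CH2 bond of the spirocyclopropane to give the gem-dimethyl group, and because no carbocation is involved a phenonium-type 1,2-aryl shift cannot scramble the stereocentre.

**Step 8**
Reactants: 12 1,2-dimethoxy-5-methyl-3-[(1S)-1,2,2-trimethylcyclopentyl]benzene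
Product: 13 5-methyl-3-[(1S)-1,2,2-trimethylcyclopentyl]benzene-1,2-diol
Conditions: BBr3, CH2Cl2, −78 → 0 °C; then H2O (under Ar)
Reagents that add atoms: none
Why: BBr3 cleavage of aryl methyl ethers (boron-assisted SN2 at the methyl groups) frees the catechol without touching the all-carbon stereocentre.

**Step 9**
Reactants: 13 5-methyl-3-[(1S)-1,2,2-trimethylcyclopentyl]benzene-1,2-diol (two molecules)
Product: 16 3-{[3,4-dihydroxy-5-((1S)-1,2,2-trimethylcyclopentyl)phenyl]methyl}-4-methyl-6-[(1S)-1,2,2-trimethylcyclopentyl]benzene-1,2-diol (target), via o-quinone 14 (not isolated), via quinone methide 15 (not isolated)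
Conditions: Ag2O (0.5 equiv), Na2SO4, CH2Cl2, 0 °C; filter; then (PhO)2P(O)OH (10 mol %), HFIP, 0 °C → rt, Ar
Reagents that add atoms: none
Why: Proposed new method: two-electron oxidation of half of 13 gives o-quinone 14, whose acid/HFIP-promoted vinylogous enolisation of the para-methyl group gives 2-hydroxy-p-quinone methide 15 (a masked 3,4-dihydroxybenzyl cation), and the remaining 13 adds through its only unhindered activated ring position (ortho to OH, next to the methyl) in a 1,6-Friedel–Crafts addition followed by rearomatisation, while biaryl coupling is disfavoured because it would be tetra-ortho-substituted; the closest known reaction type is the acid-catalysed 1,6-addition of phenols to para-quinone methides together with the tautomerisation of 4-alkyl-o-quinones to quinone methides; both stereocentres are remote and untouched.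

**Compound list**

1 | 3,4-dimethoxytoluene | Cc1ccc(OC)c(OC)c1 | starting material
2 | N-methoxy-N-methylacetamide | CC(=O)N(C)OC | starting material
3 | (2,3-dimethoxy-5-methylphenyl)lithium | [Li]c1cc(C)cc(OC)c1OC | intermediate (not isolated)
4 | 1-(2,3-dimethoxy-5-methylphenyl)ethan-1-one | CC(=O)c1cc(C)cc(OC)c1OC | intermediate
5 | cyclobutyltriphenylphosphonium bromide | [Br-].C1CC(C1)[P+](c1ccccc1)(c1ccccc1)c1ccccc1 | starting material
6 | cyclobutylidene(triphenyl)phosphorane | C1CC(C1)=P(c1ccccc1)(c1ccccc1)c1ccccc1 | intermediate (not isolated)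
7 | 1-(1-cyclobutylideneethyl)-2,3-dimethoxy-5-methylbenzene | CC(=C1CCC1)c1cc(C)cc(OC)c1OC | intermediate
8 | (2S)-2-(2,3-dimethoxy-5-methylphenyl)-2-methyl-1-oxaspiro[2.3]hexane | C[C@@]1(c2cc(C)cc(OC)c2OC)OC13CCC3 | intermediate
9 | (2R)-2-(2,3-dimethoxy-5-methylphenyl)-2-methylcyclopentan-1-one | COc1cc(C)cc([C@@]2(C)CCCC2=O)c1OC | intermediate
10 | 1,2-dimethoxy-5-methyl-3-[(1S)-1-methyl-2-methylidenecyclopentyl]benzene | COc1cc(C)cc([C@@]2(C)CCCC2=C)c1OC | intermediate
11 | (4S)-4-(2,3-dimethoxy-5-methylphenyl)-4-methylspiro[2.4]heptane | COc1cc(C)cc([C@@]2(C)CCCC23CC3)c1OC | intermediate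
12 | 1,2-dimethoxy-5-methyl-3-[(1S)-1,2,2-trimethylcyclopentyl]benzene ((S)-herbertenediol dimethyl ether) | COc1cc(C)cc([C@@]2(C)CCCC2(C)C)c1OC | intermediate
13 | 5-methyl-3-[(1S)-1,2,2-trimethylcyclopentyl]benzene-1,2-diol ((S)-herbertenediol) | Cc1cc(O)c(O)c([C@@]2(C)CCCC2(C)C)c1 | intermediate
14 | 5-methyl-3-[(1S)-1,2,2-trimethylcyclopentyl]cyclohexa-3,5-diene-1,2-dione | CC1=CC(=O)C(=O)C([C@@]2(C)CCCC2(C)C)=C1 | intermediate (not isolated)
15 | 2-hydroxy-4-methylidene-6-[(1S)-1,2,2-trimethylcyclopentyl]cyclohexa-2,5-dien-1-one | C=C1C=C(O)C(=O)C([C@@]2(C)CCCC2(C)C)=C1 | intermediate (not isolated)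
16 | 3-{[3,4-dihydroxy-5-((1S)-1,2,2-trimethylcyclopentyl)phenyl]methyl}-4-methyl-6-[(1S)-1,2,2-trimethylcyclopentyl]benzene-1,2-diol | Cc1cc([C@@]2(C)CCCC2(C)C)c(O)c(O)c1Cc1cc(O)c(O)c([C@@]2(C)CCCC2(C)C)c1 | target

**Totals**

Total step count: 9. Longest linear sequence: 9 (step 9 joins two molecules from the same sequence).

**Three steps most likely to fail**

Step 9 (the proposed new step). The o-quinone may couple through a ring carbon or oxygen instead of tautomerising, and the product catechols can be re-oxidised and oligomerise, so the reaction would be run to partial conversion with recovery of 13. The fallback uses known chemistry, sets out from 13 (with 12, held back from step 7, as the nucleophile) and comes back at 16. Acetylation (Ac2O, pyridine, DMAP) gives 5-methyl-3-[(1S)-1,2,2-trimethylcyclopentyl]-1,2-phenylene diacetate F4. Wohl–Ziegler bromination (NBS, AIBN, PhCF3, 80 °C), which the acetates steer to the benzylic methyl by deactivating the ring, gives 5-(bromomethyl)-3-[(1S)-1,2,2-trimethylcyclopentyl]-1,2-phenylene diacetate F5. Friedel–Crafts benzylation of 12 at its only accessible ring position with F5 (ZnCl2, CH2Cl2, 0 °C → rt) gives the mixed dimethyl ether/diacetate dimer F6. BBr3 (CH2Cl2, −78 → 0 °C) followed by MeOH/HCl removes all four protecting groups and gives 16.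

Step 3. A tetrasubstituted alkene carrying an ortho-substituted, electron-rich aryl group may be epoxidised slowly or with modest enantioselectivity. The fallback sets out from 7 and comes back at 9, and moves the asymmetric event from the epoxidation to the rearrangement. m-CPBA (NaHCO3, CH2Cl2, 0 °C) gives racemic 2-(2,3-dimethoxy-5-methylphenyl)-2-methyl-1-oxaspiro[2.3]hexane F1. A chiral Brønsted acid (BINOL- or SPINOL-derived N-triflylphosphoramide, 5–10 mol %, PhMe, −20 °C) then runs the ring expansion as an enantioconvergent House–Meinwald rearrangement: ionisation erases the stereocentre of F1 and the migration inside the chiral ion pair resets it, giving (R)-9.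

Step 4. The electron-rich aryl group can let the epoxide open to a free benzylic cation before migration, which would erode the enantiomeric excess or divert material to the allylic alcohol. The fallback avoids any benzylic cation, sets out from 1 (through aryllithium 3) and comes back at 9. Aryllithium 3 opens cyclopentene oxide (BF3·OEt2, THF, −78 °C) to racemic trans-2-(2,3-dimethoxy-5-methylphenyl)cyclopentan-1-ol F2. Dess–Martin oxidation gives racemic 2-(2,3-dimethoxy-5-methylphenyl)cyclopentan-1-one F3. Asymmetric phase-transfer methylation of its enolate (MeI, 50% aq KOH, PhMe, 0 °C, 1–2 mol % chiral N-spiro binaphthyl ammonium bromide) gives (R)-9.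

Further compounds

F1 | step 3 | racemic 2-(2,3-dimethoxy-5-methylphenyl)-2-methyl-1-oxaspiro[2.3]hexane | CC1(c2cc(C)cc(OC)c2OC)OC13CCC3
F2 | step 4 | racemic trans-2-(2,3-dimethoxy-5-methylphenyl)cyclopentan-1-ol (one enantiomer drawn) | O[C@@H]1CCC[C@H]1c1cc(C)cc(OC)c1OC
F3 | step 4 | racemic 2-(2,3-dimethoxy-5-methylphenyl)cyclopentan-1-one | O=C1CCCC1c1cc(C)cc(OC)c1OC
F4 | step 9 | 5-methyl-3-[(1S)-1,2,2-trimethylcyclopentyl]-1,2-phenylene diacetate | CC(=O)Oc1cc(C)cc([C@@]2(C)CCCC2(C)C)c1OC(C)=O
F5 | step 9 | 5-(bromomethyl)-3-[(1S)-1,2,2-trimethylcyclopentyl]-1,2-phenylene diacetate | CC(=O)Oc1cc(CBr)cc([C@@]2(C)CCCC2(C)C)c1OC(C)=O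
F6 | step 9 | 5-{[2,3-dimethoxy-6-methyl-4-((1S)-1,2,2-trimethylcyclopentyl)phenyl]methyl}-3-[(1S)-1,2,2-trimethylcyclopentyl]-1,2-phenylene diacetate | Cc1cc([C@@]2(C)CCCC2(C)C)c(OC)c(OC)c1Cc1cc(OC(C)=O)c(OC(C)=O)c([C@@]2(C)CCCC2(C)C)c1
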